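## The problem

Compound 21 is a diaryl ether whose bridging oxygen is flanked by two ortho substituents on each ring: the C1 methyl ester on ring A, and the C2' hydroxymethyl and C6' prenyloxy groups on ring B. A C–O–C linkage this crowded is the bond least accessible to copper- or palladium-mediated aryl etherification, so the way the ether oxygen is attached decides the synthesis. There are no stereocentres; the selectivity problems are regiochemical. Two benzene rings carry eight substituents, and the four oxygens must end up differentiated: one methyl ether kept on ring B, one prenyl ether on each ring, and the ether bridge. The two aryl prenyl ethers are the fragile groups: acids cleave them, strong heating triggers Claisen rearrangement, and they tolerate neither peracids nor hydrogenation, so they must be introduced late. The benzylic alcohol on ring B is ionizable, and the ester on ring A sits between two ortho oxygens, which makes it hindered (useful at the end) and a chelating partner for Lewis acids (useful for unmasking C2–O). The enabling feature is the pattern of ring A: ester at C1, oxygen at C2 and C6, hydrogen at C3 and C5, methyl at C4. This is what results when the diene C3=C4–C5=C6 of a 3-carbomethoxy-4-aryloxy-6-methyl-2-pyrone takes up the two carbons of a ketene acetal and expels its lactone bridge. In that pyrone the future ether carbon C6 of ring A is not yet aromatic but the β-carbon of a doubly activated enoate, so the congested oxygen bridge can be made by addition–elimination.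

## Retrosynthesis

**21 to 20.** The last disconnection is a change of oxidation level at the ring B carbon: alcohol 21 is traced to aldehyde 20. Carrying this carbon as a formyl group needs no protecting group, because the aldehyde tolerates the Lewis-acid and carbonate steps that precede it. A protected alcohol would be ionized or lost in the Lewis-acid step. The forward step is a hydride reduction that must spare the ester, which its two ortho substituents make easy.

**20 to 18 and 19.** Both O–CH2 bonds of the prenyl ethers are cut, leading to bis-phenol 18 and two equivalents of 19. Putting the prenyl groups on last keeps them away from peracid, Lewis acid and prolonged heating. The precursor loses ten carbons and both sensitive alkenes. The forward step needs O- rather than C-alkylation and must reach the hydrogen-bonded salicylate hydroxyl.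

**18 to 17.** The two phenols are traced to a methyl ether at C2 of ring A and a benzyl ether at C6' of ring B. These are the forms in which the two oxygens arrive: from the ketene acetal and from the ring B starting material. One Lewis-acid operation should cleave both. The C2 methyl ether is singled out by chelation to the neighbouring ester, whereas the ring B methyl ether has no carbonyl neighbour. The forward step needs this discrimination and clean disposal of the benzyl cation.

**17 to 13 and 14 (key disconnection).** Ring A is opened at C1–C2 and C3–C4. The retron is a cycloaddition of pyrone 13 with ketene acetal 14 through the bridged lactone 15 and the diene 16. The neighbouring cuts are worse: cutting the aryl C6–O bond asks for etherification between two doubly ortho-substituted arenes, and cutting the C1–ester bond asks for metalation of a polyoxygenated diaryl ether. The pyrone precursor has one ring fewer and holds the ester, the ether oxygen and the methyl group in fixed relation. The forward reaction must bond the CH2 terminus of 14 to the methyl-bearing pyrone carbon and must leave the aryloxy-bearing carbon and the ring B aldehyde alone.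

**13 to 6 and 12.** The vinylic C4–O bond of the pyrone is cut. The forward reaction is an addition–elimination of the phenoxide of 12 on chloride 6. A chloride is preferred to a sulfonate because it is smaller and more electrophilic and offers the phenoxide no second electrophilic centre. The two fragments are each one ring with no shared functionality.

**6 to 5, then to 1 and 2.** The C–Cl bond goes back to the enol of hydroxypyrone 5. The pyrone ring is cut at the ring-oxygen-to-carbonyl bond and at the malonate-to-acyl bond, giving malonate 1 and acetylketene 3, released from dioxinone 2, by way of tricarbonyl 4. Both starting materials are bulk chemicals, and the forward step needs C-acylation followed by lactonization.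

**12 to 10, 8 and 7.** The formyl C–C bond of 12 is cut. Phenol 10 has only one free ortho position and its para position is blocked, so a magnesium-directed formylation via 11 cannot go elsewhere. Phenol 10 comes from aldehyde 8 by exchange of the formyl carbon for oxygen (Baeyer–Villiger, via formate 9), and 8 from commercial 7 by benzylation. Benzyl is chosen because it survives peracid, base and heat and leaves in the same operation as the C2 methyl group.

## Roads not taken

Alternative 1: Ring B would be built last by a vinylketene benzannulation. The cut removes C3'–C4', C5'–C6' and C6'–C1' and leads to the racemic cyclobutenone A1, whose C4 already carries the ring A aryloxy group, and to the alkoxyalkyne A2.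
- **Forward step:** heating A1 with A2 should cause 4π ring opening, [2+2] addition of A2, a second ring opening and a 6π closure, giving phenol A3.
- **Merits:** the ring B pattern is dictated by the mechanism. A3 arrives with only the C6' hydroxyl free and the ring A prenyl ether in place, so only one prenylation and one desilylation remain. That is one step fewer than the chosen endgame and needs no Lewis acid.
- **Weak points:** A1 is hard to make. Its C4–O bond joins an sp3 carbon of a strained, base-sensitive enone to a hindered, hydrogen-bonded phenolic oxygen. A2 is volatile and unstable. The ring A prenyl ether, with a free ortho position, must survive benzannulation temperatures near the onset of Claisen rearrangement.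
- **Comparison:** the endgame is better, but the difficulty moves into the precursor. The chosen plan sets against it a diaryl ether oxygen attached under mild ionic conditions and thermal chemistry done before any prenyl group is present.

Alternative 2: The cut falls on C6–O and C1–CO2 of ring A at once, uniting silyl triflate A4, the cesium salt of phenol A5 and carbon dioxide A6.
- **Forward step:** fluoride-induced aryne formation from A4, addition of the phenoxide oxygen at the position remote from the MOM ether, and carboxylation of the aryl anion formed next to that ether should give acid A7.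
- **Merits:** this is the most convergent of the four plans. Two bonds at the congested C1/C6 edge form in one flask, and the inductive effect of the alkoxy group controls orientation.
- **Weak points:** the aryl anion must capture A6 faster than it is protonated. A6 reversibly carboxylates the phenoxide oxygen and lowers its nucleophilicity. A5 is doubly ortho-substituted. Precedent for such three-component unions lies mainly with nitrogen nucleophiles. A4 takes several steps, and A7 still needs esterification of a hindered acid, MOM removal and double prenylation.
- **Comparison:** if the union worked, the route would be about as long as the chosen one and more convergent. The chosen plan offers a ring-forming step with direct precedent, regiochemistry fixed by construction, and no competition with proton quench.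

Alternative 3: The C1–carbonyl bond is cut and the ester is traced to the oxygen at C2 as the aryl methyl carbonate A8.
- **Forward step:** a lithium amide base should metalate C1 between the two aryl oxygens; an anionic ortho-Fries shift moves the methoxycarbonyl group to C1, and the freed phenoxide is alkylated in the same flask by 19 to give A9, one desilylation away from 21.
- **Merits:** this is the shortest endgame. It needs no dealkylation and no ring A protecting group, and the ester arrives last.
- **Weak points:** carbonates migrate less reliably than carbamates, because the base can attack the carbonyl. The substrate offers competing acidic sites: the O–CH2 of the ring B prenyl ether (Wittig rearrangement), C5'–H between two alkoxy groups, and the silyloxymethyl CH2. A8 still contains the diaryl ether, which would come from an Ullmann-type coupling, though with only ring B doubly ortho-substituted.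
- **Comparison:** alternative 3 is better in protecting-group economy and in steps after the ether is made. The chosen plan avoids organolithium chemistry in the presence of prenyl ethers and avoids any metal-mediated aryl etherification.

Key step: step 7

Assumption: 14 is taken as a purchasable reagent and is distilled from a trace of base before use, since adventitious acid would polymerize it and activate the ring B aldehyde toward it.

## Route

Step 1
Reactants: 1 dimethyl malonate; 2 2,2,6-trimethyl-4H-1,3-dioxin-4-one
Product: 5 methyl 4-hydroxy-6-methyl-2-oxo-2H-pyran-3-carboxylate, via acetylketene 3 (not isolated), via dimethyl 2-(3-oxobutanoyl)malonate 4 (not isolated)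
Conditions: NaH, THF, 0 °C; then 2, toluene, 110 °C (acetone distilled off); aq. HCl
Reagents that add atoms: none
Why: Retro-[4+2] of the dioxinone releases acetylketene, which C-acylates the sodium malonate (acylketene trapping); the tricarbonyl then lactonizes through the ketone enol oxygen with loss of methanol, driven by formation of the strongly acidic 4-hydroxypyrone salt.

Step 2
Reactants: 5 methyl 4-hydroxy-6-methyl-2-oxo-2H-pyran-3-carboxylate
Product: 6 methyl 4-chloro-6-methyl-2-oxo-2H-pyran-3-carboxylate
Conditions: (COCl)2, DMF (cat.), CH2Cl2, 0 °C to rt; used crude
Reagents that add atoms: oxalyl chloride, O=C(Cl)C(=O)Cl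
Why: Deoxychlorination of a vinylogous carboxylic acid through the Vilsmeier chloroiminium ion (O-activation, then chloride addition–elimination at C4), as practised on 4-hydroxy-2-pyrones and 4-hydroxycoumarins; ester and lactone are untouched.

Step 3
Reactants: 7 2-hydroxy-4-methoxybenzaldehyde
Product: 8 2-(benzyloxy)-4-methoxybenzaldehyde
Conditions: BnBr, K2CO3, DMF, 60 °C
Reagents that add atoms: benzyl bromide, BrCc1ccccc1
Why: Williamson ether synthesis on the only phenol; warming overcomes the hydrogen bond to the formyl group.

Step 4
Reactants: 8 2-(benzyloxy)-4-methoxybenzaldehyde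
Product: 10 2-(benzyloxy)-4-methoxyphenol, via 2-(benzyloxy)-4-methoxyphenyl formate 9 (not isolated)
Conditions: mCPBA, CH2Cl2, 0 °C to rt; then K2CO3, MeOH, rt
Reagents that add atoms: mCPBA, O=C(OO)c1cccc(Cl)c1
Why: Baeyer–Villiger (Dakin-type) oxidation; the electron-rich aryl group, with alkoxy donors ortho and para to the formyl carbon, migrates in the Criegee intermediate to give the formate, which is methanolysed to the phenol.

Step 5
Reactants: 10 2-(benzyloxy)-4-methoxyphenol
Product: 12 3-(benzyloxy)-2-hydroxy-5-methoxybenzaldehyde, via 2-(benzyloxy)-6-(hydroxymethyl)-4-methoxyphenol 11 (not isolated)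
Conditions: MgCl2, Et3N, (CH2O)n, MeCN, reflux; aq. HCl
Reagents that add atoms: paraformaldehyde (as formaldehyde), C=O
Why: Magnesium-mediated ortho-formylation (Casnati–Skattebøl); the chloromagnesium phenoxide delivers formaldehyde to the only free ortho carbon (the para carbon bears the methoxy group), and a second formaldehyde oxidizes the hydroxymethyl intermediate by magnesium-templated hydride transfer.

Step 6
Reactants: 6 methyl 4-chloro-6-methyl-2-oxo-2H-pyran-3-carboxylate; 12 3-(benzyloxy)-2-hydroxy-5-methoxybenzaldehyde
Product: 13 methyl 4-[2-(benzyloxy)-6-formyl-4-methoxyphenoxy]-6-methyl-2-oxo-2H-pyran-3-carboxylate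
Conditions: K2CO3, MeCN, 0 °C to rt
Reagents that add atoms: none
Why: Addition–elimination (vinylogous nucleophilic acyl substitution): the phenoxide adds to C4, the β-carbon of both the lactone and the ester, and chloride leaves; an sp2 carbon of a non-aromatic ring is far less sensitive to the two ortho substituents of the phenoxide than an aryl halide in a metal-mediated etherification.

Step 7
Reactants: 13 methyl 4-[2-(benzyloxy)-6-formyl-4-methoxyphenoxy]-6-methyl-2-oxo-2H-pyran-3-carboxylate; 14 1,1-dimethoxyethene
Product: 17 methyl 2-[2-(benzyloxy)-6-formyl-4-methoxyphenoxy]-6-methoxy-4-methylbenzoate, via bridged lactone cycloadduct 15 (not isolated), via dimethoxycyclohexadiene ester 16 (not isolated)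
Conditions: 14 (5 equiv), toluene, 110–120 °C, sealed tube, base-washed glass
Reagents that add atoms: none
Why: This is an inverse-electron-demand Diels–Alder reaction: the HOMO of ketene acetal 14 and the LUMO of the pyrone diene C3=C4–C5=C6, lowered by the C3 ester and the lactone carbonyl, combine in a concerted but strongly asynchronous [4+2] in which the CH2 terminus of 14 bonds to pyrone C6 and the acetal carbon to pyrone C3. The bridged lactone 15 then loses its CO2 bridge by retro-[4+2] to give diene 16, which aromatizes by loss of methanol across its CH2–C(OMe)2 bond. The closest known reaction type is the thermal cycloaddition of 3-carbomethoxy-2-pyrones with 1,1-dimethoxyethene to give methyl 2-methoxybenzoates. Ring A is closed by the intermolecular cycloaddition itself, both ring bonds (C1–C2 and C3–C4 in ring A numbering) forming in one suprafacial event, and becomes benzenoid after the two eliminations. No stereocentre survives: the two bridgehead centres of 15 form as a racemate and are erased on aromatization. The step needs regioselectivity (CH2 to the methyl-bearing pyrone C6, not the reverse orientation) and site selectivity (no addition–elimination at the aryloxy-bearing C4, no addition to the ring B aldehyde). Orientation follows from the polarization of the diene, C6 being the vinylogous acceptor terminus of both carbonyl groups; C4 is deactivated by oxygen lone-pair donation and shielded by the 2,6-disubstituted aryl group, and the aldehyde, without Lewis-acid activation, is a far weaker acceptor than the pyrone, which is why acid-free conditions are specified.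

Step 8
Reactants: 17 methyl 2-[2-(benzyloxy)-6-formyl-4-methoxyphenoxy]-6-methoxy-4-methylbenzoate
Product: 18 methyl 2-(2-formyl-6-hydroxy-4-methoxyphenoxy)-6-hydroxy-4-methylbenzoate
Conditions: BCl3, C6HMe5, CH2Cl2, −78 to 0 °C; MeOH, then aq. NaHCO3
Reagents that add atoms: none
Why: BCl3 cleaves the benzyl ether at low temperature, with pentamethylbenzene as a non-coordinating Friedel–Crafts trap for the benzyl cation, and on warming cleaves the C2 methyl ether through a six-membered chelate with the neighbouring ester carbonyl (chelation-controlled demethylation); the ring B methyl ether has no ortho carbonyl and should stay, as should the ester and the aldehyde.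

Step 9
Reactants: 18 methyl 2-(2-formyl-6-hydroxy-4-methoxyphenoxy)-6-hydroxy-4-methylbenzoate; 19 prenyl bromide (1-bromo-3-methylbut-2-ene)
Product: 20 methyl 2-{2-formyl-4-methoxy-6-[(3-methylbut-2-en-1-yl)oxy]phenoxy}-4-methyl-6-[(3-methylbut-2-en-1-yl)oxy]benzoate
Conditions: 19 (3 equiv), K2CO3, DMF, 50 °C
Reagents that add atoms: none
Why: Double Williamson O-alkylation; K2CO3 in DMF favours O- over C-prenylation, gentle warming brings in the hydrogen-bonded salicylate hydroxyl, and the temperature stays far below that of aryl prenyl ether Claisen rearrangement.

Step 10
Reactants: 20 methyl 2-{2-formyl-4-methoxy-6-[(3-methylbut-2-en-1-yl)oxy]phenoxy}-4-methyl-6-[(3-methylbut-2-en-1-yl)oxy]benzoate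
Product: 21 methyl 2-{2-(hydroxymethyl)-4-methoxy-6-[(3-methylbut-2-en-1-yl)oxy]phenoxy}-4-methyl-6-[(3-methylbut-2-en-1-yl)oxy]benzoate
Conditions: NaBH4, MeOH–THF, 0 °C
Reagents that add atoms: none
Why: Chemoselective borohydride reduction of the aryl aldehyde; the methyl ester, flanked by two ortho substituents, and the prenyl ethers should not react under these conditions.

## Compound list

1 | dimethyl malonate | COC(=O)CC(=O)OC | starting material
2 | 2,2,6-trimethyl-4H-1,3-dioxin-4-one | CC1=CC(=O)OC(C)(C)O1 | starting material
3 | acetylketene (but-1-ene-1,3-dione) | CC(=O)C=C=O | intermediate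
4 | dimethyl 2-(3-oxobutanoyl)malonate | CC(=O)CC(=O)C(C(=O)OC)C(=O)OC | intermediate
5 | methyl 4-hydroxy-6-methyl-2-oxo-2H-pyran-3-carboxylate | COC(=O)C1=C(O)C=C(C)OC1=O | intermediate
6 | methyl 4-chloro-6-methyl-2-oxo-2H-pyran-3-carboxylate | COC(=O)C1=C(Cl)C=C(C)OC1=O | intermediate
7 | 2-hydroxy-4-methoxybenzaldehyde | COc1ccc(C=O)c(O)c1 | starting material
8 | 2-(benzyloxy)-4-methoxybenzaldehyde | COc1ccc(C=O)c(OCc2ccccc2)c1 | intermediate
9 | 2-(benzyloxy)-4-methoxyphenyl formate | COc1ccc(OC=O)c(OCc2ccccc2)c1 | intermediate
10 | 2-(benzyloxy)-4-methoxyphenol | COc1ccc(O)c(OCc2ccccc2)c1 | intermediate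
11 | 2-(benzyloxy)-6-(hydroxymethyl)-4-methoxyphenol | COc1cc(CO)c(O)c(OCc2ccccc2)c1 | intermediate
12 | 3-(benzyloxy)-2-hydroxy-5-methoxybenzaldehyde | COc1cc(C=O)c(O)c(OCc2ccccc2)c1 | intermediate
13 | methyl 4-[2-(benzyloxy)-6-formyl-4-methoxyphenoxy]-6-methyl-2-oxo-2H-pyran-3-carboxylate | COC(=O)C1=C(Oc2c(C=O)cc(OC)cc2OCc2ccccc2)C=C(C)OC1=O | intermediate
14 | 1,1-dimethoxyethene | C=C(OC)OC | starting material
15 | methyl 5-[2-(benzyloxy)-6-formyl-4-methoxyphenoxy]-8,8-dimethoxy-1-methyl-3-oxo-2-oxabicyclo[2.2.2]oct-5-ene-4-carboxylate (racemic bridged lactone) | COC(=O)C12C(=O)OC(C)(CC1(OC)OC)C=C2Oc1c(C=O)cc(OC)cc1OCc1ccccc1 | intermediate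
16 | methyl 2-[2-(benzyloxy)-6-formyl-4-methoxyphenoxy]-6,6-dimethoxy-4-methylcyclohexa-1,3-diene-1-carboxylate | COC(=O)C1=C(Oc2c(C=O)cc(OC)cc2OCc2ccccc2)C=C(C)CC1(OC)OC | intermediate
17 | methyl 2-[2-(benzyloxy)-6-formyl-4-methoxyphenoxy]-6-methoxy-4-methylbenzoate | COC(=O)c1c(OC)cc(C)cc1Oc1c(C=O)cc(OC)cc1OCc1ccccc1 | intermediate
18 | methyl 2-(2-formyl-6-hydroxy-4-methoxyphenoxy)-6-hydroxy-4-methylbenzoate | COC(=O)c1c(O)cc(C)cc1Oc1c(C=O)cc(OC)cc1O | intermediate
19 | prenyl bromide (1-bromo-3-methylbut-2-ene) | CC(C)=CCBr | starting material
20 | methyl 2-{2-formyl-4-methoxy-6-[(3-methylbut-2-en-1-yl)oxy]phenoxy}-4-methyl-6-[(3-methylbut-2-en-1-yl)oxy]benzoate | COC(=O)c1c(OCC=C(C)C)cc(C)cc1Oc1c(C=O)cc(OC)cc1OCC=C(C)C | intermediate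
21 | methyl 2-{2-(hydroxymethyl)-4-methoxy-6-[(3-methylbut-2-en-1-yl)oxy]phenoxy}-4-methyl-6-[(3-methylbut-2-en-1-yl)oxy]benzoate | COC(=O)c1c(OCC=C(C)C)cc(C)cc1Oc1c(CO)cc(OC)cc1OCC=C(C)C | target

## Step count and risks

Total: 10 steps. Longest linear sequence: 8 steps (steps 3 to 10, from 7); the pyrone branch (steps 1 and 2) joins at step 6.

**Step 7 (key step).** The 4-aryloxy donor and the 6-methyl group make this pyrone a weaker diene than the parent systems, so prolonged heating will be needed. Under such conditions the ketene acetal may be diverted to addition at the ring B aldehyde, or to addition–elimination at pyrone C4 with expulsion of the 2-formylphenoxide, which the formyl group makes a good nucleofuge.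

The fallback removes the formyl group from the cycloaddition substrate. It sets out from 12 and comes back at 17:
- Reduction of 12 with NaBH4 gives diol 11, here isolated.
- Silylation of the primary hydroxyl (TBSCl, imidazole, CH2Cl2, 0 °C) gives 2-(benzyloxy)-6-({[tert-butyl(dimethyl)silyl]oxy}methyl)-4-methoxyphenol F1.
- Coupling of F1 with 6 as in step 6 gives the silyloxymethyl pyrone ether F2.
- Cycloaddition of F2 with 14 runs through the bridged lactone F3 and the dimethoxycyclohexadiene F4 to the silyloxymethyl diaryl ether F5.
- Tetrabutylammonium fluoride frees the benzylic alcohol F6, and MnO2 in CH2Cl2 oxidizes it to 17.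

This costs four extra steps but offers the ketene acetal no carbonyl other than the pyrone and a poorer leaving group at C4.

**Step 1.** Acetylketene 3 may dimerize or acylate the malonate on oxygen faster than on carbon, and the enolate of 4 may fail to lactonize under basic conditions. The fallback avoids free acylketene. It sets out from 1 and comes back at 5: sodium dimethyl malonate is acylated with diketene at 0 °C by nucleophilic opening of the β-lactone, 4 is isolated after acidification, and it is lactonized in a separate acid-catalysed step (TsOH, toluene, reflux, methanol removed). No new compound arises.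

**Step 6.** Hydrolysis or carbonate-induced decomposition of the very electrophilic chloride 6 may outrun addition of the chelated, weakly nucleophilic and doubly flanked phenoxide of 12. The fallback trades reactivity for stability by changing the electrophile class. It sets out from 5 and comes back at 13: sulfonylation (TsCl, Et3N, CH2Cl2) gives the purifiable tosylate methyl 6-methyl-4-{[(4-methylphenyl)sulfonyl]oxy}-2-oxo-2H-pyran-3-carboxylate F7, which is displaced at C4 by the preformed cesium phenoxide of 12 (Cs2CO3, MeCN).

**Step 8.** With enough BCl3 and warming to cleave the ester-flanked methyl ether, the released benzyl cation may alkylate the electron-rich rings, or the unchelated ring B methyl ether may also be cleaved. The fallback separates the two cleavages by mechanism. It sets out from 17 and comes back at 18: hydrogenolysis of the benzyl ether (H2, Pd/C, EtOAc, stopped after one equivalent of hydrogen so that the aldehyde is kept) gives methyl 2-(2-formyl-6-hydroxy-4-methoxyphenoxy)-6-methoxy-4-methylbenzoate F8, and a limited excess of BCl3 at −78 to −20 °C then carries out only the chelation-controlled demethylation.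

## Further compounds

F1 | step 7 | 2-(benzyloxy)-6-({[tert-butyl(dimethyl)silyl]oxy}methyl)-4-methoxyphenol | COc1cc(CO[Si](C)(C)C(C)(C)C)c(O)c(OCc2ccccc2)c1
F2 | step 7 | methyl 4-[2-(benzyloxy)-6-({[tert-butyl(dimethyl)silyl]oxy}methyl)-4-methoxyphenoxy]-6-methyl-2-oxo-2H-pyran-3-carboxylate | COC(=O)C1=C(Oc2c(CO[Si](C)(C)C(C)(C)C)cc(OC)cc2OCc2ccccc2)C=C(C)OC1=O
F3 | step 7 | methyl 5-[2-(benzyloxy)-6-({[tert-butyl(dimethyl)silyl]oxy}methyl)-4-methoxyphenoxy]-8,8-dimethoxy-1-methyl-3-oxo-2-oxabicyclo[2.2.2]oct-5-ene-4-carboxylate (racemic) | COC(=O)C12C(=O)OC(C)(CC1(OC)OC)C=C2Oc1c(CO[Si](C)(C)C(C)(C)C)cc(OC)cc1OCc1ccccc1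
F4 | step 7 | methyl 2-[2-(benzyloxy)-6-({[tert-butyl(dimethyl)silyl]oxy}methyl)-4-methoxyphenoxy]-6,6-dimethoxy-4-methylcyclohexa-1,3-diene-1-carboxylate | COC(=O)C1=C(Oc2c(CO[Si](C)(C)C(C)(C)C)cc(OC)cc2OCc2ccccc2)C=C(C)CC1(OC)OC
F5 | step 7 | methyl 2-[2-(benzyloxy)-6-({[tert-butyl(dimethyl)silyl]oxy}methyl)-4-methoxyphenoxy]-6-methoxy-4-methylbenzoate | COC(=O)c1c(OC)cc(C)cc1Oc1c(CO[Si](C)(C)C(C)(C)C)cc(OC)cc1OCc1ccccc1
F6 | step 7 | methyl 2-[2-(benzyloxy)-6-(hydroxymethyl)-4-methoxyphenoxy]-6-methoxy-4-methylbenzoate | COC(=O)c1c(OC)cc(C)cc1Oc1c(CO)cc(OC)cc1OCc1ccccc1
F0 | step 1 | none | none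
F7 | step 6 | methyl 6-methyl-4-{[(4-methylphenyl)sulfonyl]oxy}-2-oxo-2H-pyran-3-carboxylate | COC(=O)C1=C(OS(=O)(=O)c2ccc(C)cc2)C=C(C)OC1=O
F8 | step 8 | methyl 2-(2-formyl-6-hydroxy-4-methoxyphenoxy)-6-methoxy-4-methylbenzoate | COC(=O)c1c(OC)cc(C)cc1Oc1c(C=O)cc(OC)cc1O
A1 | alternative 1 | methyl 2-{[2-({[tert-butyl(dimethyl)silyl]oxy}methyl)-4-oxocyclobut-2-en-1-yl]oxy}-4-methyl-6-[(3-methylbut-2-en-1-yl)oxy]benzoate (racemic) | COC(=O)c1c(OCC=C(C)C)cc(C)cc1OC1C(=O)C=C1CO[Si](C)(C)C(C)(C)C
A2 | alternative 1 | methoxyethyne | COC#C
A3 | alternative 1 | methyl 2-[2-({[tert-butyl(dimethyl)silyl]oxy}methyl)-6-hydroxy-4-methoxyphenoxy]-4-methyl-6-[(3-methylbut-2-en-1-yl)oxy]benzoate | COC(=O)c1c(OCC=C(C)C)cc(C)cc1Oc1c(CO[Si](C)(C)C(C)(C)C)cc(OC)cc1O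
A4 | alternative 2 | 3-(methoxymethoxy)-5-methyl-2-(trimethylsilyl)phenyl trifluoromethanesulfonate | COCOc1cc(C)cc(OS(=O)(=O)C(F)(F)F)c1[Si](C)(C)C
A5 | alternative 2 | 2-({[tert-butyl(dimethyl)silyl]oxy}methyl)-4-methoxy-6-(methoxymethoxy)phenol | COCOc1cc(OC)cc(CO[Si](C)(C)C(C)(C)C)c1O
A6 | alternative 2 | carbon dioxide | O=C=O
A7 | alternative 2 | 2-[2-({[tert-butyl(dimethyl)silyl]oxy}methyl)-4-methoxy-6-(methoxymethoxy)phenoxy]-6-(methoxymethoxy)-4-methylbenzoic acid | O=C(O)c1c(OCOC)cc(C)cc1Oc1c(CO[Si](C)(C)C(C)(C)C)cc(OC)cc1OCOC
A8 | alternative 3 | 3-[2-({[tert-butyl(dimethyl)silyl]oxy}methyl)-4-methoxy-6-[(3-methylbut-2-en-1-yl)oxy]phenoxy]-5-methylphenyl methyl carbonate | COC(=O)Oc1cc(C)cc(Oc2c(CO[Si](C)(C)C(C)(C)C)cc(OC)cc2OCC=C(C)C)c1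
A9 | alternative 3 | methyl 2-[2-({[tert-butyl(dimethyl)silyl]oxy}methyl)-4-methoxy-6-[(3-methylbut-2-en-1-yl)oxy]phenoxy]-4-methyl-6-[(3-methylbut-2-en-1-yl)oxy]benzoate | COC(=O)c1c(OCC=C(C)C)cc(C)cc1Oc1c(CO[Si](C)(C)C(C)(C)C)cc(OC)cc1OCC=C(C)C
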